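**Strategy.** The two tetrahydrofuran rings of the 3,7-dioxabicyclo[3.3.0]octane share the bond C1–C5, and the chain C8–C1–C5–C4 (two OCH2 carbons flanking the ring-fusion carbons) is a masked 5-alkoxybutenolide. The route rests on cutting C5–C6 and C1–C2. In one pot the lithiated dithiane of the cis-dihydrobenzofuran aldehyde (ring B) adds to the β-carbon of (5S)-5-(d-menthyloxy)furan-2(5H)-one, and the enolate is trapped with O-silylated vanillin (ring A), fixing C5, C1 and C2. The precursor is a fully silyl-protected 2-aryl-1,3-dithiane made by enantioselective carbenoid C–H insertion. Both ether rings are closed last at the primary carbons, preserving the endo benzylic centres.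

Key step: step 12

**Remarks and assumptions**
- Numbering: the core is numbered as 3,7-dioxabicyclo[3.3.0]octane (C1, C5 ring fusion; C2 bears ring A; C6 bears ring B; C4, C8 are OCH2). Ring A is the guaiacyl on C2, ring B the arene of the dihydrobenzofuran, ring C the guaiacyl on the dihydrobenzofuran.
- Abbreviations: TIPS = triisopropylsilyl; TBS = tert-butyldimethylsilyl; ArA = 3-methoxy-4-(triisopropylsilyloxy)phenyl; ArB = (2S,3S)-3-[(tert-butyldimethylsilyloxy)methyl]-7-methoxy-2-ArA-2,3-dihydro-1-benzofuran-5-yl (2,3-cis); d-menthyl = (1S,2R,5S)-2-isopropyl-5-methylcyclohexyl.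
- Target stereochemistry as planned for: both aryl groups endo on the bicycle (1S,2S,5S,6S) and a 2,3-cis (2S,3S) dihydrobenzofuran.
- Protecting groups: the phenols are carried as TIPS ethers (more robust than smaller silyl ethers towards n-BuLi and LiAlH4) and the primary alcohol as a TBS ether; all three fall in one fluoride step.
- Starting material: the ring B aldehyde carbon is carried as a nitrile (3-bromo-4-hydroxy-5-methoxybenzonitrile, taken as a catalogue compound), which needs no protection through the carbenoid step.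
- Catalyst sense: the (S)-tert-leucinate catalyst is taken, by analogy with simpler aryl benzyl ethers, to give the (2R,3S) cis ester, so its antipode Rh2(R-PTTL)4 (dirhodium tetrakis[N-phthaloyl-(R)-tert-leucinate]) is specified. If the sense is opposite on this substrate, the S catalyst is used instead.

**Route**

Step 1
Reactants: 1 furfural
Product: 3 5-hydroxyfuran-2(5H)-one, via furfural endoperoxide 2 (not isolated)
Conditions: O2, rose bengal (cat.), MeOH, visible light, rt
Reagents that add atoms: dioxygen, O=O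
Why: Dye-sensitised singlet oxygen adds to the furan diene in a [4+2] cycloaddition and methanolysis of endoperoxide 2 expels the formyl carbon as methyl formate, a standard photooxygenation giving the racemic hydroxybutenolide whose acetal centre is set in the next step.

Step 2
Reactants: 3 5-hydroxyfuran-2(5H)-one; 4 d-menthol
Product: 5 (5S)-5-(d-menthyloxy)furan-2(5H)-one
Conditions: CSA (cat.), toluene, reflux (Dean–Stark); crystallisation from petroleum ether, mother liquor re-equilibrated with CSA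
Reagents that add atoms: none
Why: Acid-catalysed acetalisation gives both acetal epimers, and because this centre epimerises under acid while the (5S) d-menthyl diastereomer is the crystalline one, a crystallisation-induced asymmetric transformation should deliver the single diastereomer.

Step 3
Reactants: 6 vanillin
Product: 7 3-methoxy-4-(triisopropylsilyloxy)benzaldehyde
Conditions: TIPSCl, imidazole, DMF, rt
Reagents that add atoms: triisopropylsilyl chloride, CC(C)[Si](Cl)(C(C)C)C(C)C
Why: Imidazole-mediated silylation of a phenol, with the bulky silyl group chosen to survive n-BuLi and LiAlH4 later.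

Step 4
Reactants: 7 3-methoxy-4-(triisopropylsilyloxy)benzaldehyde
Product: 8 [3-methoxy-4-(triisopropylsilyloxy)phenyl]methanol
Conditions: NaBH4, MeOH, 0 °C
Reagents that add atoms: none
Why: Chemoselective borohydride reduction of an aromatic aldehyde that leaves the aryl silyl ether intact.

Step 5
Reactants: 9 3-bromo-4-hydroxy-5-methoxybenzonitrile; 8 [3-methoxy-4-(triisopropylsilyloxy)phenyl]methanol
Product: 10 3-bromo-5-methoxy-4-[(ArA)methoxy]benzonitrile
Conditions: PPh3, DIAD, THF, 0 °C → rt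
Reagents that add atoms: none
Why: Mitsunobu etherification of an acidic phenol with a primary benzylic alcohol forms the aryl benzyl ether without preparing the ionisation-prone 4-silyloxybenzyl halide.

Step 6
Reactants: 10 3-bromo-5-methoxy-4-[(ArA)methoxy]benzonitrile
Product: 11 tert-butyl 2-{5-cyano-3-methoxy-2-[(ArA)methoxy]phenyl}acetate
Conditions: BrZnCH2CO2t-Bu, Pd(dba)2 (2 mol%), P(t-Bu)3 (2 mol%), THF, rt
Reagents that add atoms: (2-tert-butoxy-2-oxoethyl)zinc bromide, CC(C)(C)OC(=O)C[Zn]Br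
Why: Palladium-catalysed α-arylation of an ester by Negishi-type coupling of the aryl bromide with a Reformatsky zinc enolate runs under neutral conditions that tolerate nitrile, benzylic ether and silyl ether.

Step 7
Reactants: 11 tert-butyl 2-{5-cyano-3-methoxy-2-[(ArA)methoxy]phenyl}acetate
Product: 12 tert-butyl 2-{5-cyano-3-methoxy-2-[(ArA)methoxy]phenyl}-2-diazoacetate
Conditions: p-ABSA, DBU, MeCN, 0 °C → rt
Reagents that add atoms: 4-acetamidobenzenesulfonyl azide, CC(=O)Nc1ccc(cc1)S(=O)(=O)N=[N+]=[N-]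
Why: Regitz diazo transfer to the benzylic ester methylene, acidic enough for DBU, gives the donor/acceptor diazo ester.

Step 8
Reactants: 12 tert-butyl 2-{5-cyano-3-methoxy-2-[(ArA)methoxy]phenyl}-2-diazoacetate
Product: 13 tert-butyl (2S,3R)-2-ArA-5-cyano-7-methoxy-2,3-dihydro-1-benzofuran-3-carboxylate
Conditions: Rh2(R-PTTL)4 (1 mol%), toluene, −78 → −40 °C
Reagents that add atoms: none
Why: Chiral dirhodium carboxylate-catalysed intramolecular carbene insertion into the electron-rich benzylic ether C–H bond (1,5-insertion) closes the dihydrofuran ring with the 2-aryl and 3-ester groups cis as the kinetic outcome of the concerted insertion, and the tert-leucinate ligand shell sets the absolute configuration at C2 and C3.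

Step 9
Reactants: 13 tert-butyl (2S,3R)-2-ArA-5-cyano-7-methoxy-2,3-dihydro-1-benzofuran-3-carboxylate
Product: 14 (2S,3S)-2-ArA-3-(hydroxymethyl)-7-methoxy-2,3-dihydro-1-benzofuran-5-carbaldehyde
Conditions: i-Bu2AlH (5 equiv), CH2Cl2, −78 → 0 °C; then 1 M aq. HCl, 0 °C
Reagents that add atoms: water, O
Why: Aluminium hydride reduction takes the ester to the primary alcohol and stops at the N-aluminio aldimine for the nitrile, which hydrolyses to the aldehyde on work-up, and the non-basic conditions leave the epimerisable cis C3 centre untouched.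

Step 10
Reactants: 14 (2S,3S)-2-ArA-3-(hydroxymethyl)-7-methoxy-2,3-dihydro-1-benzofuran-5-carbaldehyde
Product: 15 [(2S,3S)-2-ArA-5-(1,3-dithian-2-yl)-7-methoxy-2,3-dihydro-1-benzofuran-3-yl]methanol
Conditions: HS(CH2)3SH, I2 (10 mol%), CH2Cl2, rt
Reagents that add atoms: propane-1,3-dithiol, SCCCS
Why: Iodine-catalysed dithioacetalisation of an aromatic aldehyde is mild enough for the acid-sensitive cis-2-aryl-dihydrobenzofuran and the aryl silyl ethers.

Step 11
Reactants: 15 [(2S,3S)-2-ArA-5-(1,3-dithian-2-yl)-7-methoxy-2,3-dihydro-1-benzofuran-3-yl]methanol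
Product: 16 2-ArB-1,3-dithiane
Conditions: TBSCl, imidazole, DMF, rt
Reagents that add atoms: tert-butyldimethylsilyl chloride, CC(C)(C)[Si](C)(C)Cl
Why: Routine silylation of the primary alcohol, so that this hydroxyl is neither deprotonated in the key step nor sulfonylated in the ring-closing step.

Step 12
Reactants: 16 2-ArB-1,3-dithiane; 5 (5S)-5-(d-menthyloxy)furan-2(5H)-one; 7 3-methoxy-4-(triisopropylsilyloxy)benzaldehyde
Product: 19 (3R,4S,5S)-3-[(S)-ArA(hydroxy)methyl]-4-(2-ArB-1,3-dithian-2-yl)-5-(d-menthyloxy)oxolan-2-one, via 2-lithio-2-ArB-1,3-dithiane 17 (not isolated), via lithium lactone enolate 18 (not isolated)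
Conditions: n-BuLi (1.05 equiv), THF, −78 °C; 5, −78 °C; 7, −78 °C; sat. aq. NH4Cl at −78 °C
Reagents that add atoms: none
Why: Deprotonation of 16 gives the sulfur-stabilised benzylic anion 17, which adds 1,4 to butenolide 5, and the resulting enolate 18 is captured by aldehyde 7 in an aldol addition, so C5–C6 and C1–C2 are formed in one pot and no ring is closed. The closest known reaction type is the tandem Michael addition–aldol reaction of lithiated 2-aryl-1,3-dithianes with 5-alkoxyfuran-2(5H)-ones and aromatic aldehydes. C5 is controlled by the acetal carbon C4, the nucleophile entering the face anti to the menthyloxy group. C1 is controlled by C5, the aldehyde approaching the enolate face opposite the bulky dithianyl group to give the 3,4-trans lactone. C2 is controlled by a closed lithium-bridged chair (Zimmerman–Traxler) transition state of the ring-constrained (E)-enolate, which should favour the anti carbinol; this is the least secure element and requires the cold quench to prevent retro-aldol equilibration. The step needs 1,4- over 1,2-addition, which the soft, delocalised and hindered aryl dithiane anion and the unhindered β-carbon of the butenolide secure.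

Step 13
Reactants: 19 (3R,4S,5S)-3-[(S)-ArA(hydroxy)methyl]-4-(2-ArB-1,3-dithian-2-yl)-5-(d-menthyloxy)oxolan-2-one
Product: 20 (3R,4S,5S)-3-[(S)-ArA(hydroxy)methyl]-4-(ArB-carbonyl)-5-(d-menthyloxy)oxolan-2-one
Conditions: Hg(ClO4)2, CaCO3, THF–H2O (5:1), 0 °C
Reagents that add atoms: water, O
Why: Thiophilic, divalent-mercury-assisted hydrolysis of the dithioacetal under carbonate buffering unmasks the aryl ketone without touching silyl ethers, acetal or lactone, and the now enolisable C5 already sits in the thermodynamically preferred trans,trans arrangement.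

Step 14
Reactants: 20 (3R,4S,5S)-3-[(S)-ArA(hydroxy)methyl]-4-(ArB-carbonyl)-5-(d-menthyloxy)oxolan-2-one
Product: 21 (3R,4R,5S)-3-[(S)-ArA(hydroxy)methyl]-4-[(S)-ArB(hydroxy)methyl]-5-(d-menthyloxy)oxolan-2-one
Conditions: 2-methyl-CBS-oxazaborolidine (1 equiv, whichever enantiomer gives the (S)-carbinol at C6), BH3·SMe2 (2.5 equiv), THF, −20 °C, slow addition of 20; MeOH
Reagents that add atoms: none
Why: Corey–Bakshi–Shibata reduction, in which the chosen oxazaborolidine enantiomer distinguishes the aryl group (large) from the branched alkyl residue, should deliver hydride to the face giving the (S)-carbinol at C6, a sense that Felkin–Anh attack anti to the acetal-bearing carbon C4 should reinforce.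

Step 15
Reactants: 21 (3R,4R,5S)-3-[(S)-ArA(hydroxy)methyl]-4-[(S)-ArB(hydroxy)methyl]-5-(d-menthyloxy)oxolan-2-one
Product: 22 (1S,2S,3S,4S)-1-ArA-4-ArB-2,3-bis(hydroxymethyl)butane-1,4-diol
Conditions: LiAlH4, THF, 0 °C → rt; H2O, aq. NaOH work-up
Reagents that add atoms: none
Why: Exhaustive aluminium hydride reduction opens the lactone and reduces the aldehyde released at C4 when the menthyloxy hemiacetal collapses, giving the 1,4-diol without touching any stereocentre and releasing the auxiliary.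

Step 16
Reactants: 22 (1S,2S,3S,4S)-1-ArA-4-ArB-2,3-bis(hydroxymethyl)butane-1,4-diol
Product: 24 (1S,2S,5S,6S)-2-ArA-6-ArB-3,7-dioxabicyclo[3.3.0]octane, via bis-mesylate 23 (not isolated)
Conditions: MsCl (2.3 equiv), pyridine–CH2Cl2, −10 °C → rt
Reagents that add atoms: none
Why: Selective sulfonylation of the two primary hydroxyls gives 23, whose benzylic hydroxyls at C2 and C6 displace the primary mesylates at C4 and C8 in two 5-exo-tet intramolecular Williamson closures, so no benzylic C–O bond is broken and both configurations pass unchanged into the endo,endo bicycle (excess MsCl in the cold sulfonylates both primary positions before one primary hydroxyl can attack the other).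

Step 17
Reactants: 24 (1S,2S,5S,6S)-2-ArA-6-ArB-3,7-dioxabicyclo[3.3.0]octane
Product: 25 CNP0303197.1
Conditions: TBAF, AcOH, THF, 0 °C → rt
Reagents that add atoms: none
Why: Fluoride-mediated cleavage of the two aryl and one alkyl silyl ethers under acetic acid buffering avoids the strong acid that would epimerise the endo benzylic ether centres.

**Compound list**

1 | furfural | O=Cc1ccco1 | starting material
2 | furfural endoperoxide (2,3,7-trioxabicyclo[2.2.1]hept-5-ene-1-carbaldehyde) | O=CC12C=CC(OO1)O2 | intermediate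
3 | 5-hydroxyfuran-2(5H)-one (racemic) | O=C1C=CC(O)O1 | intermediate
4 | d-menthol, (1S,2R,5S)-2-isopropyl-5-methylcyclohexan-1-ol | CC(C)[C@H]1CC[C@H](C)C[C@@H]1O | starting material
5 | (5S)-5-(d-menthyloxy)furan-2(5H)-one | O=C1C=C[C@@H](O[C@H]2C[C@@H](C)CC[C@@H]2C(C)C)O1 | intermediate
6 | vanillin | COc1cc(C=O)ccc1O | starting material
7 | 3-methoxy-4-(triisopropylsilyloxy)benzaldehyde | COc1cc(C=O)ccc1O[Si](C(C)C)(C(C)C)C(C)C | intermediate
8 | [3-methoxy-4-(triisopropylsilyloxy)phenyl]methanol | COc1cc(CO)ccc1O[Si](C(C)C)(C(C)C)C(C)C | intermediate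
9 | 3-bromo-4-hydroxy-5-methoxybenzonitrile | COc1cc(C#N)cc(Br)c1O | starting material
10 | 3-bromo-5-methoxy-4-[(ArA)methoxy]benzonitrile | COc1cc(C#N)cc(Br)c1OCc1ccc(O[Si](C(C)C)(C(C)C)C(C)C)c(OC)c1 | intermediate
11 | tert-butyl 2-{5-cyano-3-methoxy-2-[(ArA)methoxy]phenyl}acetate | COc1cc(C#N)cc(CC(=O)OC(C)(C)C)c1OCc1ccc(O[Si](C(C)C)(C(C)C)C(C)C)c(OC)c1 | intermediate
12 | tert-butyl 2-{5-cyano-3-methoxy-2-[(ArA)methoxy]phenyl}-2-diazoacetate | COc1cc(C#N)cc(C(=[N+]=[N-])C(=O)OC(C)(C)C)c1OCc1ccc(O[Si](C(C)C)(C(C)C)C(C)C)c(OC)c1 | intermediate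
13 | tert-butyl (2S,3R)-2-ArA-5-cyano-7-methoxy-2,3-dihydro-1-benzofuran-3-carboxylate (2,3-cis) | N#Cc1cc(OC)c2c(c1)[C@@H](C(=O)OC(C)(C)C)[C@@H](c1ccc(O[Si](C(C)C)(C(C)C)C(C)C)c(OC)c1)O2 | intermediate
14 | (2S,3S)-2-ArA-3-(hydroxymethyl)-7-methoxy-2,3-dihydro-1-benzofuran-5-carbaldehyde (2,3-cis) | O=Cc1cc(OC)c2c(c1)[C@@H](CO)[C@@H](c1ccc(O[Si](C(C)C)(C(C)C)C(C)C)c(OC)c1)O2 | intermediate
15 | [(2S,3S)-2-ArA-5-(1,3-dithian-2-yl)-7-methoxy-2,3-dihydro-1-benzofuran-3-yl]methanol | S1CCCSC1c1cc(OC)c2c(c1)[C@@H](CO)[C@@H](c1ccc(O[Si](C(C)C)(C(C)C)C(C)C)c(OC)c1)O2 | intermediate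
16 | 2-ArB-1,3-dithiane | S1CCCSC1c1cc(OC)c2c(c1)[C@@H](CO[Si](C)(C)C(C)(C)C)[C@@H](c1ccc(O[Si](C(C)C)(C(C)C)C(C)C)c(OC)c1)O2 | intermediate
17 | 2-lithio-2-ArB-1,3-dithiane | [Li]C1(SCCCS1)c1cc(OC)c2c(c1)[C@@H](CO[Si](C)(C)C(C)(C)C)[C@@H](c1ccc(O[Si](C(C)C)(C(C)C)C(C)C)c(OC)c1)O2 | intermediate
18 | lithium enolate of (4S,5S)-4-(2-ArB-1,3-dithian-2-yl)-5-(d-menthyloxy)oxolan-2-one | [Li]OC1=C[C@H](C2(c3cc(OC)c4c(c3)[C@@H](CO[Si](C)(C)C(C)(C)C)[C@@H](c3ccc(O[Si](C(C)C)(C(C)C)C(C)C)c(OC)c3)O4)SCCCS2)[C@@H](O[C@H]2C[C@@H](C)CC[C@@H]2C(C)C)O1 | intermediate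
19 | (3R,4S,5S)-3-[(S)-ArA(hydroxy)methyl]-4-(2-ArB-1,3-dithian-2-yl)-5-(d-menthyloxy)oxolan-2-one (trans,trans lactone, anti aldol) | COc1cc([C@@H](O)[C@@H]2C(=O)O[C@H](O[C@H]3C[C@@H](C)CC[C@@H]3C(C)C)[C@H]2C2(c3cc(OC)c4c(c3)[C@@H](CO[Si](C)(C)C(C)(C)C)[C@@H](c3ccc(O[Si](C(C)C)(C(C)C)C(C)C)c(OC)c3)O4)SCCCS2)ccc1O[Si](C(C)C)(C(C)C)C(C)C | intermediate
20 | (3R,4S,5S)-3-[(S)-ArA(hydroxy)methyl]-4-(ArB-carbonyl)-5-(d-menthyloxy)oxolan-2-one | COc1cc([C@@H](O)[C@@H]2C(=O)O[C@H](O[C@H]3C[C@@H](C)CC[C@@H]3C(C)C)[C@H]2C(=O)c2cc(OC)c3c(c2)[C@@H](CO[Si](C)(C)C(C)(C)C)[C@@H](c2ccc(O[Si](C(C)C)(C(C)C)C(C)C)c(OC)c2)O3)ccc1O[Si](C(C)C)(C(C)C)C(C)C | intermediate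
21 | (3R,4R,5S)-3-[(S)-ArA(hydroxy)methyl]-4-[(S)-ArB(hydroxy)methyl]-5-(d-menthyloxy)oxolan-2-one | COc1cc([C@@H](O)[C@@H]2C(=O)O[C@H](O[C@H]3C[C@@H](C)CC[C@@H]3C(C)C)[C@H]2[C@H](O)c2cc(OC)c3c(c2)[C@@H](CO[Si](C)(C)C(C)(C)C)[C@@H](c2ccc(O[Si](C(C)C)(C(C)C)C(C)C)c(OC)c2)O3)ccc1O[Si](C(C)C)(C(C)C)C(C)C | intermediate
22 | (1S,2S,3S,4S)-1-ArA-4-ArB-2,3-bis(hydroxymethyl)butane-1,4-diol | COc1cc([C@@H](O)[C@H](CO)[C@@H](CO)[C@H](O)c2cc(OC)c3c(c2)[C@@H](CO[Si](C)(C)C(C)(C)C)[C@@H](c2ccc(O[Si](C(C)C)(C(C)C)C(C)C)c(OC)c2)O3)ccc1O[Si](C(C)C)(C(C)C)C(C)C | intermediate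
23 | (2S,3S)-2-[(S)-ArA(hydroxy)methyl]-3-[(S)-ArB(hydroxy)methyl]butane-1,4-diyl dimethanesulfonate | COc1cc([C@@H](O)[C@H](COS(C)(=O)=O)[C@@H](COS(C)(=O)=O)[C@H](O)c2cc(OC)c3c(c2)[C@@H](CO[Si](C)(C)C(C)(C)C)[C@@H](c2ccc(O[Si](C(C)C)(C(C)C)C(C)C)c(OC)c2)O3)ccc1O[Si](C(C)C)(C(C)C)C(C)C | intermediate
24 | (1S,2S,5S,6S)-2-ArA-6-ArB-3,7-dioxabicyclo[3.3.0]octane (both aryl groups endo) | COc1cc([C@H]2OC[C@@H]3[C@H]2CO[C@@H]3c2cc(OC)c3c(c2)[C@@H](CO[Si](C)(C)C(C)(C)C)[C@@H](c2ccc(O[Si](C(C)C)(C(C)C)C(C)C)c(OC)c2)O3)ccc1O[Si](C(C)C)(C(C)C)C(C)C | intermediate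
25 | CNP0303197.1, (1S,2S,5S,6S)-2-(4-hydroxy-3-methoxyphenyl)-6-[(2S,3S)-2-(4-hydroxy-3-methoxyphenyl)-3-(hydroxymethyl)-7-methoxy-2,3-dihydro-1-benzofuran-5-yl]-3,7-dioxabicyclo[3.3.0]octane (both aryl groups endo, dihydrobenzofuran 2,3-cis) | COc1cc([C@H]2OC[C@@H]3[C@H]2CO[C@@H]3c2cc(OC)c3c(c2)[C@@H](CO)[C@@H](c2ccc(O)c(OC)c2)O3)ccc1O | target

**Step count and risk**

Total steps: 17. Longest linear sequence: 15 steps (6 to 25 through steps 3–17).

Steps most likely to fail:

1. Step 12. The aldehyde may be taken up with poor facial discrimination at C2 (syn instead of anti carbinol), or the aldolate may equilibrate by retro-aldol before the quench. Fallback: the coupling of 16, 5 and 7 is run as before, but C2 is no longer set by the C–C bond formation. The mixture of 19 and the C2-epimeric syn aldol F1 is oxidised without separation (SO3·pyridine, DMSO, i-Pr2NEt, CH2Cl2, 0 °C; the dithiane tolerates activated-DMSO oxidation) to the single β-keto lactone F2. C2 is then created by reduction with LiBH(s-Bu)3 in THF at −78 °C. This bulky, non-chelating hydride should attack in the Felkin–Anh sense anti to the lactone carbonyl and give the anti carbinol. The fallback sets out from 16 and returns to the route at 19.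

2. Step 14. The oxazaborolidine may fail to override the intrinsic facial bias of the hindered aryl ketone, or the reduction may be sluggish, giving poor selectivity at C6. Fallback: the separate enantioselective reduction is dropped. From 20, LiAlH4 (THF, 0 °C → rt) reduces ketone, lactone and acetal in one operation to 22 together with the C6-epimeric tetraol F3. The mixture is taken through the conditions of step 16 and gives, via 23 and the C6-epimeric bis-mesylate F4, 24 and the ring-B-exo furofuran F5. Endo,endo and endo,exo furofurans differ markedly in shape and polarity and should be separable by chromatography, so the selectivity problem becomes a late separation and one step is saved. The fallback sets out from 20 and returns at 24.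

3. Step 8. Enantioselectivity (or cis selectivity) may erode through a stepwise hydride-transfer pathway at the very electron-rich benzylic ether, or oxonium ylide formation may compete with insertion. Fallback: catalyst control is replaced by enzymatic kinetic resolution. Alcohol 15 of insufficient enantiomeric purity is treated with Burkholderia cepacia lipase and vinyl acetate in t-BuOMe at rt, the lipase preparation being chosen so that the (2R,3R) antipode is acylated to the acetate F6. F6 is removed by chromatography and leaves (2S,3S)-15; any residual antipode is removed once more as a diastereomer after step 12. The fallback sets out from 15 and returns at 15.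

**Further compounds**

F1 | step 12 | (3R,4S,5S)-3-[(R)-ArA(hydroxy)methyl]-4-(2-ArB-1,3-dithian-2-yl)-5-(d-menthyloxy)oxolan-2-one (C2 epimer of 19) | COc1cc([C@H](O)[C@@H]2C(=O)O[C@H](O[C@H]3C[C@@H](C)CC[C@@H]3C(C)C)[C@H]2C2(c3cc(OC)c4c(c3)[C@@H](CO[Si](C)(C)C(C)(C)C)[C@@H](c3ccc(O[Si](C(C)C)(C(C)C)C(C)C)c(OC)c3)O4)SCCCS2)ccc1O[Si](C(C)C)(C(C)C)C(C)C
F2 | step 12 | (3R,4S,5S)-3-(ArA-carbonyl)-4-(2-ArB-1,3-dithian-2-yl)-5-(d-menthyloxy)oxolan-2-one | COc1cc(C(=O)[C@@H]2C(=O)O[C@H](O[C@H]3C[C@@H](C)CC[C@@H]3C(C)C)[C@H]2C2(c3cc(OC)c4c(c3)[C@@H](CO[Si](C)(C)C(C)(C)C)[C@@H](c3ccc(O[Si](C(C)C)(C(C)C)C(C)C)c(OC)c3)O4)SCCCS2)ccc1O[Si](C(C)C)(C(C)C)C(C)C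
F3 | step 14 | (1S,2S,3S,4R)-1-ArA-4-ArB-2,3-bis(hydroxymethyl)butane-1,4-diol (C6 epimer of 22) | COc1cc([C@@H](O)[C@H](CO)[C@@H](CO)[C@@H](O)c2cc(OC)c3c(c2)[C@@H](CO[Si](C)(C)C(C)(C)C)[C@@H](c2ccc(O[Si](C(C)C)(C(C)C)C(C)C)c(OC)c2)O3)ccc1O[Si](C(C)C)(C(C)C)C(C)C
F4 | step 14 | (2S,3S)-2-[(S)-ArA(hydroxy)methyl]-3-[(R)-ArB(hydroxy)methyl]butane-1,4-diyl dimethanesulfonate (C6 epimer of 23) | COc1cc([C@@H](O)[C@H](COS(C)(=O)=O)[C@@H](COS(C)(=O)=O)[C@@H](O)c2cc(OC)c3c(c2)[C@@H](CO[Si](C)(C)C(C)(C)C)[C@@H](c2ccc(O[Si](C(C)C)(C(C)C)C(C)C)c(OC)c2)O3)ccc1O[Si](C(C)C)(C(C)C)C(C)C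
F5 | step 14 | (1S,2S,5S,6R)-2-ArA-6-ArB-3,7-dioxabicyclo[3.3.0]octane (ring A endo, ring B exo) | COc1cc([C@H]2OC[C@@H]3[C@H]2CO[C@H]3c2cc(OC)c3c(c2)[C@@H](CO[Si](C)(C)C(C)(C)C)[C@@H](c2ccc(O[Si](C(C)C)(C(C)C)C(C)C)c(OC)c2)O3)ccc1O[Si](C(C)C)(C(C)C)C(C)C
F6 | step 8 | [(2R,3R)-2-ArA-5-(1,3-dithian-2-yl)-7-methoxy-2,3-dihydro-1-benzofuran-3-yl]methyl acetate | S1CCCSC1c1cc(OC)c2c(c1)[C@H](COC(C)=O)[C@H](c1ccc(O[Si](C(C)C)(C(C)C)C(C)C)c(OC)c1)O2
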